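Retrosynthetic overview
- Feature: in the cyclopentane ring (C5–C9), the fully substituted C8 carries exocyclic C10 and sits next to oxygenated C7. This C7–C8(–C10) array is read as a six-membered ring C5–C6–C7–C10–C8–C9 from which C10 was pushed out by a 1,2-shift of C7 onto C8.
- Endgame: C1 isovalerate and C7 p-coumarate by acylation, and the C11 alcohol from its aldehyde. The trans C7/C8 diol comes from the convex β-epoxide of C7=C8, inverted at C8 through its own C10 alkoxide. The C7=C8–C10 enoate comes from conjugation of the contraction product.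
- Key disconnection: cyclopentene ester ⇒ 8-diazo-6-en-10-one of a cis-fused 2-oxadecalin, by photochemical Wolff contraction.
- Oxadecalin ⇒ Diels–Alder addition of a 1-methoxy-3-silyloxybutadiene to an enantiopure 6-alkoxypyranone made from furfuryl alcohol. C11 comes from carbonylation of the C3=C4 enol triflate.
- Ring order: pyran (Achmatowicz), then the six-membered carbocycle (Diels–Alder), then the five-membered carbocycle (contraction). C1 carries a PMB acetal rather than an ester, because two i-Bu2AlH reductions lie ahead.

Key step: step 10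

Conventions: iridoid numbering is used throughout. In 8–13, C10 is still a ring member between C7 and C8. β is the face of H-5 and H-9 (the convex face of the carbocycle) and α is the opposite face.
Assumption: a commercial lipase that forms the (S)-acetate faster is taken to be available by screening, since both enantiopreferences occur among commercial lipases.

Step 1
Reactants: 1 furfuryl alcohol
Product: 2 6-hydroxy-2H-pyran-3(6H)-one (racemic lactol)
Conditions: mCPBA, CH2Cl2, 0 °C → rt
Reagents that add atoms: m-chloroperbenzoic acid, OOC(=O)c1cccc(Cl)c1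
Why: Achmatowicz rearrangement; oxidation of the furan gives the open (Z)-enedione, whose primary hydroxyl closes on the aldehyde, so the pyran ring with C1, C3, C4, C5 and C9 is in place while C1 stays configurationally labile.

Step 2
Reactants: 2 6-hydroxy-2H-pyran-3(6H)-one
Product: 3 (S)-6-acetoxy-2H-pyran-3(6H)-one
Conditions: immobilised Burkholderia cepacia lipase, vinyl acetate, i-Pr2O, rt
Reagents that add atoms: vinyl acetate, C=COC(C)=O
Why: Lipase-catalysed acylative dynamic kinetic resolution; the lactol enantiomers interconvert through the open enedione while the enzyme acetylates one of them irreversibly, which fixes C1 as S (enantiopurity to be checked by chiral HPLC before going on).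

Step 3
Reactants: 3 (S)-6-acetoxy-2H-pyran-3(6H)-one; 4 4-methoxybenzyl alcohol
Product: 5 (R)-6-(4-methoxybenzyloxy)-2H-pyran-3(6H)-one (same spatial arrangement as 3)
Conditions: Pd2(dba)3·CHCl3 (2.5 mol %), PPh3 (10 mol %), CH2Cl2, 0 °C
Reagents that add atoms: 4-methoxybenzyl alcohol (4), COc1ccc(CO)cc1
Why: Tsuji–Trost-type substitution at the anomeric allylic position; zerovalent palladium ionises the acetate with inversion and the alcohol attacks the oxygen-bearing terminus anti to the metal, so double inversion retains C1 and swaps the ester (which steps 12 and 14 would cleave) for a base- and hydride-stable acetal that DDQ can remove.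

Step 4
Reactants: 6 (E)-4-methoxybut-3-en-2-one
Product: 7 (E)-3-(tert-butyldimethylsilyloxy)-1-methoxybuta-1,3-diene
Conditions: TBSOTf, Et3N, Et2O, 0 °C → rt
Reagents that add atoms: tert-butyldimethylsilyl triflate, CC(C)(C)[Si](C)(C)OS(=O)(=O)C(F)(F)F
Why: Soft enolisation and O-silylation of the vinylogous ester; the TBS enol ether is chosen over the TMS one because it has to survive steps 6 and 7.

Step 5
Reactants: 5 (R)-6-(4-methoxybenzyloxy)-2H-pyran-3(6H)-one; 7 silyloxydiene
Product: 8 cis-fused 2-oxadecalin adduct (C4 ketone, 1β-OPMB, H-5β, H-9β, 6α-OMe, C7=C10 TBS enol ether)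
Conditions: toluene, BHT (trace), 90 °C
Reagents that add atoms: diene 7, CO/C=C/C(=C)O[Si](C)(C)C(C)(C)C
Why: Normal-demand Diels–Alder reaction; the nucleophilic CH2 terminus (C8) bonds to the enone β-carbon C9 and the methoxy terminus (C6) to C5, suprafacial addition anti to the pseudoaxial 1β-OPMB group sets H-5 and H-9 β and cis, and the endo rule places 6-OMe α (a centre that is lost in step 8).

Step 6
Reactants: 8 Diels–Alder adduct
Product: 9 C3=C4 enol triflate of 8
Conditions: KN(SiMe3)2, THF, −78 °C; N-(5-chloro-2-pyridyl)triflimide, −78 °C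
Reagents that add atoms: N-(5-chloro-2-pyridyl)bis(trifluoromethanesulfonimide), O=S(=O)(N(c1ccc(Cl)cn1)S(=O)(=O)C(F)(F)F)C(F)(F)F
Why: Kinetic enolate formation and O-triflation; the hindered amide base takes an accessible C3 methylene proton rather than the tertiary ring-fusion H-5 shielded by C6-OMe, and the low temperature prevents enolate equilibration and loss of methoxide, while acetal and silyl enol ether are inert.

Step 7
Reactants: 9 enol triflate
Product: 10 C11 methyl ester (C3=C4 β-alkoxyacrylate, silyl enol ether and 6α-OMe retained)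
Conditions: Pd(OAc)2 (5 mol %), PPh3 (10 mol %), CO (1 atm), Et3N, MeOH–DMF, rt
Reagents that add atoms: carbon monoxide, [C-]#[O+]; methanol, CO
Why: Palladium-catalysed methoxycarbonylation of an enol triflate (oxidative addition, CO insertion, methanolysis) brings in C11 and creates the push–pull alkene without touching a stereocentre.

Step 8
Reactants: 10 C11 methyl ester
Product: 11 enone (C6=C7–C10=O, C8H2, 1β-OPMB, C11 methyl ester)
Conditions: 1 M aq HCl, THF, 0 °C → rt
Reagents that add atoms: none
Why: Acid hydrolysis of the silyl enol ether followed by acid-catalysed β-elimination of methanol is the standard unmasking of 1-methoxy-3-silyloxydiene adducts, and the C1 acetal resists ionisation because O2 is tied up in the vinylogous carbonate.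

Step 9
Reactants: 11 enone
Product: 13 8-diazo-6-en-10-one (cis-fused 2-oxadecalin diazo enone), via 8-trifluoroacetyl enone 12 (not isolated)
Conditions: LiN(SiMe3)2, THF, −78 °C; CF3CO2CH2CF3; aq HCl wash; then MsN3, Et3N, H2O (1 equiv), MeCN, rt
Reagents that add atoms: methanesulfonyl azide, CS(=O)(=O)N=[N+]=[N-]; 2,2,2-trifluoroethyl trifluoroacetate, O=C(OCC(F)(F)F)C(F)(F)F (its CF3CO group stays only in 12)
Why: Detrifluoroacetylative Regitz-type diazo transfer; kinetic deprotonation of the cyclohexenone occurs at the α′ carbon C8 (C7 is vinylic), Claisen trifluoroacetylation activates just this carbon, and mesyl azide with Et3N delivers N2 with loss of the trifluoroacetyl group under conditions mild enough for the doubly allylic H-5.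

Step 10
Reactants: 13 8-diazo-6-en-10-one
Product: 15 1-O-PMB irida-3,6-diene 10,11-dimethyl ester (8α-CO2Me and H-8β), via vinylketene 14 (not isolated)
Conditions: hν (365 nm LED, Pyrex), degassed MeOH, 0 °C
Reagents that add atoms: methanol, CO
Why: Excitation of the diazo ketone, whose ring locks C=O and C=N2 s-Z, expels N2 in concert with the 1,2-shift of vinylic C7 from the carbonyl carbon C10 to C8, so that the C7–C8 bond forms, C10 leaves the ring as the carbonyl carbon of vinylketene 14, and methanol adds to C10 to give an ester dienol that ketonises at C8. The closest known reaction type is the photochemical Wolff rearrangement of cyclic 2-diazo ketones with ring contraction, including 6-diazocyclohex-2-enones, which give cyclopent-2-enecarboxylates through vinylketenes. The cyclopentene ring C5–C6–C7–C8–C9 is closed by contraction of the existing cyclohexenone, that is by an intra-ring 1,2-shift and not by an end-to-end cyclisation, so the cis C5/C9 fusion and C1 are simply carried along. The one new stereocentre, C8, is set when the planar dienol is protonated from the open convex β-face (H-8 β, ester α), and the other epimer would do no harm because C8 becomes trigonal in step 11. The step needs migration of C7 only and no free-carbene chemistry: the position of the diazo group leaves C7 as the only substituent on C10 that can migrate, the s-Z geometry favours the concerted path over O–H insertion or a hydride shift from C9, and the C6=C7–C8=C10 unit of 14 is held s-trans, which rules out closure to a cyclobutenone. Light of 365 nm is absorbed by the diazo enone only, not by the β-alkoxyacrylate, the PMB group or 15.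

Step 11
Reactants: 15 Wolff ester
Product: 16 1-O-PMB irida-3,7-diene 10,11-dimethyl ester (C7=C8 conjugated with C10)
Conditions: DBU (0.5 equiv), CH2Cl2, rt
Reagents that add atoms: none
Why: Base-mediated isomerisation of a β,γ- to an α,β-unsaturated ester; DBU removes the doubly activated H-8 and the extended enolate, which can be protonated only at C8 or C6, drains to the more stable trisubstituted C7=C8 enoate, so both C8 epimers converge and C5 and C9 stay untouched.

Step 12
Reactants: 16 conjugated diester
Product: 17 C10 allylic alcohol with C11 methyl ester retained (the 1-O-PMB acetal of genipin)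
Conditions: i-Bu2AlH (2.1 equiv), CH2Cl2, −78 °C; aq KNaC4H4O6
Reagents that add atoms: none
Why: Chemoselective 1,2-reduction of an ester; C10 is an ordinary enoate whereas the C11 carbonyl is a vinylogous carbonate deactivated by donation from O2, and the intermediate C10 enal is more reactive than either ester, so two hydrides should be spent at C10 only.

Step 13
Reactants: 17 allylic alcohol
Product: 18 7β,8β-epoxide (C10 alcohol, C11 methyl ester)
Conditions: VO(acac)2 (2 mol %), t-BuOOH (decane), CH2Cl2, 0 °C → rt
Reagents that add atoms: tert-butyl hydroperoxide, CC(C)(C)OO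
Why: Vanadium-catalysed hydroxyl-directed epoxidation; the peroxide bound through the freely rotating C10 hydroxyl reaches C7=C8 from the convex β-face, which sets the 7β C–O bond for good and C8 provisionally, while the electron-poor C3=C4 alkene and the PMB group are not oxidised.

Step 14
Reactants: 18 epoxy ester
Product: 19 7β,8β-epoxy 10,11-diol
Conditions: i-Bu2AlH (3.5 equiv), CH2Cl2, −78 °C; aq KNaC4H4O6
Reagents that add atoms: none
Why: Ester reduction with an aluminium hydride; at −78 °C the remaining ester is reduced faster than the trisubstituted epoxide is opened, and the neutral tartrate work-up spares the now electron-rich enol ether.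

Step 15
Reactants: 19 epoxy diol
Product: 21 7β,8α,10,11-tetraol (8β-CH2OH), via spiro-epoxide 20 (not isolated)
Conditions: 0.5 M aq NaOH, t-BuOH, 60 °C
Reagents that add atoms: water, O
Why: Payne rearrangement with hydroxide opening; the C10 alkoxide attacks C8 from the α-face with inversion and frees the 7β-alkoxide, the terminal 8α,10-epoxide 20 is then opened at its unhindered primary C10, so water is added with 8α-OH and 8β-CH2OH set and C7 retained, under base that leaves acetal and enol ether alone.

Step 16
Reactants: 21 tetraol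
Product: 22 C11 aldehyde 7β,8α,10-triol
Conditions: MnO2 (activated, excess), acetone, rt
Reagents that add atoms: none
Why: Allylic oxidation with MnO2; C11-OH is now the only allylic alcohol, and the resulting vinylogous formate makes C3=C4 electron-poor and acid-tolerant for steps 20–22 and stabilises the ring-closed form of lactol 28.

Step 17
Reactants: 22 aldehyde triol
Product: 23 10-O-TBS ether
Conditions: TBSCl (1.1 equiv), imidazole, DMF, 0 °C
Reagents that add atoms: tert-butyldimethylsilyl chloride, CC(C)(C)[Si](C)(C)Cl
Why: Selective silylation; the bulky silyl chloride should react with the primary C10 hydroxyl well before the secondary C7 and the tertiary C8 hydroxyls.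

Step 18
Reactants: 24 p-coumaric acid
Product: 26 (E)-4-(tert-butyldimethylsilyloxy)cinnamic acid, via bis-silyl derivative 25 (not isolated)
Conditions: TBSCl (2.5 equiv), imidazole, DMF, rt; then AcOH–THF–H2O, rt
Reagents that add atoms: tert-butyldimethylsilyl chloride, CC(C)(C)[Si](C)(C)Cl
Why: Exhaustive silylation followed by selective hydrolysis; the silyl ester is far more labile to aqueous acid than the aryl silyl ether, so only the acid is set free.

Step 19
Reactants: 23 10-O-TBS ether; 26 protected coumaric acid
Product: 27 7-O-(4-O-TBS-p-coumaroyl) ester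
Conditions: DCC, DMAP, CH2Cl2, 0 °C → rt
Reagents that add atoms: acid 26, OC(=O)/C=C/c1ccc(O[Si](C)(C)C(C)(C)C)cc1
Why: Steglich esterification; the secondary 7β-hydroxyl on the convex face is acylated with retention at C7, while the tertiary 8α-hydroxyl is too hindered to compete.

Step 20
Reactants: 27 C7 ester
Product: 28 C1 lactol (1β-OH drawn, anomerisable)
Conditions: DDQ, CH2Cl2–pH 7 phosphate buffer, 0 °C
Reagents that add atoms: none
Why: Oxidative cleavage of a p-methoxybenzyl acetal; DDQ abstracts the benzylic hydride and water releases anisaldehyde, the formyl-substituted C3=C4 alkene and the cinnamate are too electron-poor to be oxidised, the silyl ethers hold at pH 7, and the 4-acyl lactol stays ring-closed as 4-acyl iridoid aglycones do.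

Step 21
Reactants: 28 lactol; 29 isovaleric anhydride
Product: 30 1β-O-isovalerate
Conditions: pyridine, DMAP (cat.), CH2Cl2, 0 °C
Reagents that add atoms: 3-methylbutanoic anhydride (29), CC(C)CC(=O)OC(=O)CC(C)C
Why: DMAP-catalysed acylation of a lactol; the prevailing anomer has the C1 oxygen pseudoaxial (anomeric effect) and anti to the C9–C8 bond, so C1 is fixed as the 1β-ester under substrate control as in acylations of related iridoid aglycones, and the tertiary C8 hydroxyl does not react.

Step 22
Reactants: 30 bis-silyl ether
Product: 31 11-aldehyde of luzonoid A (free phenol and C10 alcohol)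
Conditions: HF·pyridine, pyridine, THF, 0 °C → rt
Reagents that add atoms: none
Why: Fluoride-mediated desilylation under buffered, mildly acidic conditions removes both TBS groups without base-induced acyl migration, and the acylal and enol ether tolerate it because the C11 formyl group disfavours ionisation at C1 and protonation at C4.

Step 23
Reactants: 31 11-aldehyde
Product: 32 luzonoid A
Conditions: NaBH4, CeCl3·7H2O, MeOH–THF, −40 → −10 °C; pH 7 buffer
Reagents that add atoms: none
Why: Luche reduction; 1,2-hydride addition to the β-alkoxy enal (as with 2-formyl glycals) gives the C11 alcohol while the two esters and the cinnamate alkene are inert to borohydride at this temperature, so the acid-sensitive enol ether allylic alcohol appears only in the last, non-acidic step.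

Compound list
1 | furfuryl alcohol | OCc1ccco1 | starting material
2 | 6-hydroxy-2H-pyran-3(6H)-one (racemic) | OC1OCC(=O)C=C1 | intermediate
3 | (S)-6-acetoxy-2H-pyran-3(6H)-one | CC(=O)O[C@@H]1OCC(=O)C=C1 | intermediate
4 | 4-methoxybenzyl alcohol | COc1ccc(CO)cc1 | starting material
5 | (R)-6-(4-methoxybenzyloxy)-2H-pyran-3(6H)-one | COc1ccc(CO[C@@H]2OCC(=O)C=C2)cc1 | intermediate
6 | (E)-4-methoxybut-3-en-2-one | CO/C=C/C(C)=O | starting material
7 | (E)-3-(tert-butyldimethylsilyloxy)-1-methoxybuta-1,3-diene | CO/C=C/C(=C)O[Si](C)(C)C(C)(C)C | intermediate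
8 | Diels–Alder adduct: cis-2-oxadecalin, C4 ketone, 1β-OPMB, 6α-OMe, C7=C10 TBS enol ether | COc1ccc(CO[C@@H]2OCC(=O)[C@H]3[C@@H](OC)C=C(O[Si](C)(C)C(C)(C)C)C[C@@H]23)cc1 | intermediate
9 | C3=C4 enol triflate | COc1ccc(CO[C@@H]2OC=C(OS(=O)(=O)C(F)(F)F)[C@H]3[C@@H](OC)C=C(O[Si](C)(C)C(C)(C)C)C[C@@H]23)cc1 | intermediate
10 | C11 methyl ester | COc1ccc(CO[C@@H]2OC=C(C(=O)OC)[C@H]3[C@@H](OC)C=C(O[Si](C)(C)C(C)(C)C)C[C@@H]23)cc1 | intermediate
11 | 6-en-10-one (enone) | COc1ccc(CO[C@@H]2OC=C(C(=O)OC)[C@H]3C=CC(=O)C[C@@H]23)cc1 | intermediate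
12 | 8-trifluoroacetyl enone (C8 labile, largely enolised) | COc1ccc(CO[C@@H]2OC=C(C(=O)OC)[C@H]3C=CC(=O)C(C(=O)C(F)(F)F)[C@@H]23)cc1 | intermediate
13 | 8-diazo-6-en-10-one (key precursor) | COc1ccc(CO[C@@H]2OC=C(C(=O)OC)[C@H]3C=CC(=O)C(=[N+]=[N-])[C@@H]23)cc1 | intermediate
14 | vinylketene (C8=C10=O) | COc1ccc(CO[C@@H]2OC=C(C(=O)OC)[C@H]3C=CC(=C=O)[C@@H]23)cc1 | intermediate
15 | 1-O-PMB irida-3,6-diene 10,11-dimethyl ester, 8α-ester (key product) | COc1ccc(CO[C@@H]2OC=C(C(=O)OC)[C@H]3C=C[C@@H](C(=O)OC)[C@@H]23)cc1 | intermediate
16 | 1-O-PMB irida-3,7-diene 10,11-dimethyl ester | COc1ccc(CO[C@@H]2OC=C(C(=O)OC)[C@H]3CC=C(C(=O)OC)[C@@H]23)cc1 | intermediate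
17 | C10 allylic alcohol, C11 ester (1-O-PMB genipin) | COc1ccc(CO[C@@H]2OC=C(C(=O)OC)[C@H]3CC=C(CO)[C@@H]23)cc1 | intermediate
18 | 7β,8β-epoxide, C11 ester | COc1ccc(CO[C@@H]2OC=C(C(=O)OC)[C@H]3C[C@@H]4O[C@]4(CO)[C@@H]23)cc1 | intermediate
19 | 7β,8β-epoxy 10,11-diol | COc1ccc(CO[C@@H]2OC=C(CO)[C@H]3C[C@@H]4O[C@]4(CO)[C@@H]23)cc1 | intermediate
20 | 8α,10-spiro-epoxide 7β,11-diol | COc1ccc(CO[C@@H]2OC=C(CO)[C@H]3C[C@H](O)[C@]4(CO4)[C@@H]23)cc1 | intermediate
21 | 7β,8α,10,11-tetraol | COc1ccc(CO[C@@H]2OC=C(CO)[C@H]3C[C@H](O)[C@](O)(CO)[C@@H]23)cc1 | intermediate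
22 | C11 aldehyde 7β,8α,10-triol | COc1ccc(CO[C@@H]2OC=C(C=O)[C@H]3C[C@H](O)[C@](O)(CO)[C@@H]23)cc1 | intermediate
23 | 10-O-TBS ether of 22 | COc1ccc(CO[C@@H]2OC=C(C=O)[C@H]3C[C@H](O)[C@](O)(CO[Si](C)(C)C(C)(C)C)[C@@H]23)cc1 | intermediate
24 | p-coumaric acid | OC(=O)/C=C/c1ccc(O)cc1 | starting material
25 | TBS ester of 4-O-TBS-p-coumaric acid | CC(C)(C)[Si](C)(C)OC(=O)/C=C/c1ccc(O[Si](C)(C)C(C)(C)C)cc1 | intermediate
26 | (E)-4-(tert-butyldimethylsilyloxy)cinnamic acid | OC(=O)/C=C/c1ccc(O[Si](C)(C)C(C)(C)C)cc1 | intermediate
27 | 7-O-(4-O-TBS-p-coumaroyl) ester | COc1ccc(CO[C@@H]2OC=C(C=O)[C@H]3C[C@H](OC(=O)/C=C/c4ccc(O[Si](C)(C)C(C)(C)C)cc4)[C@](O)(CO[Si](C)(C)C(C)(C)C)[C@@H]23)cc1 | intermediate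
28 | C1 lactol (1β-OH drawn) | O[C@@H]1OC=C(C=O)[C@H]2C[C@H](OC(=O)/C=C/c3ccc(O[Si](C)(C)C(C)(C)C)cc3)[C@](O)(CO[Si](C)(C)C(C)(C)C)[C@@H]12 | intermediate
29 | 3-methylbutanoic (isovaleric) anhydride | CC(C)CC(=O)OC(=O)CC(C)C | starting material
30 | 1β-O-isovalerate, bis-TBS, C11 aldehyde | CC(C)CC(=O)O[C@@H]1OC=C(C=O)[C@H]2C[C@H](OC(=O)/C=C/c3ccc(O[Si](C)(C)C(C)(C)C)cc3)[C@](O)(CO[Si](C)(C)C(C)(C)C)[C@@H]12 | intermediate
31 | 11-aldehyde of luzonoid A | CC(C)CC(=O)O[C@@H]1OC=C(C=O)[C@H]2C[C@H](OC(=O)/C=C/c3ccc(O)cc3)[C@](O)(CO)[C@@H]12 | intermediate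
32 | luzonoid A | CC(C)CC(=O)O[C@@H]1OC=C(CO)[C@H]2C[C@H](OC(=O)/C=C/c3ccc(O)cc3)[C@](O)(CO)[C@@H]12 | target

Total step count: 23.
Longest linear sequence: 21 steps (1 to 32 through steps 1–3, 5–17 and 19–23).

Steps most likely to fail

1. Step 10.
- Risk: nitrogen may be lost without migration. Carbene-type insertion into the O–H bond of methanol is one path. A hydride shift from C9 followed by aromatisation of the carbocycle is another. The doubly allylic H-5 may also shift under irradiation.
- Fallback (sets out from 5, returns at 16): the five-membered ring is built directly instead of by contraction.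
  - A phosphine-catalysed [3+2] cycloaddition (Lu reaction) of 5 with methyl buta-2,3-dienoate (PPh3, toluene, 110 °C) should add anti to the 1β-OPMB group, with the allenoate α-carbon bonding to C9. This gives the cis-fused 4-oxocyclopenta[c]pyran-7-carboxylate F1.
  - Kinetic enolisation and triflation as in step 6 gives the C3=C4 enol triflate F2.
  - Methoxycarbonylation as in step 7 gives 16.

2. Step 6.
- Risk: the base may remove the ring-fusion proton H-5 in competition with a C3 proton. That is followed by loss of methoxide from C6, or by triflation on the wrong side of the ketone.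
- Fallback (sets out from 5, returns at 11): a diene without a leaving group at C6 is used, and the enone is made by oxidation instead of elimination.
  - Methyl vinyl ketone with TBSOTf and Et3N gives 2-(tert-butyldimethylsilyloxy)buta-1,3-diene F3.
  - Its Diels–Alder addition to 5 (toluene, 110 °C, same facial and regiochemical sense) gives the 6-unsubstituted adduct F4, in which deprotonation at C5 no longer destroys material.
  - Triflation gives the enol triflate F5 (any regioisomer is separated here), and carbonylation gives the ester F6.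
  - Saegusa–Ito oxidation of the C7=C10 silyl enol ether (Pd(OAc)2, MeCN, rt) introduces C6=C7 and gives 11.

3. Step 12.
- Risk: discrimination between the two esters may be insufficient, so that the C11 ester is reduced in part and the enol ether becomes electron-rich before the epoxidation.
- Fallback (sets out from 16, returns at 19): the two carbons are told apart as aldehydes by their acceptor strength.
  - Excess i-Bu2AlH (CH2Cl2, −78 °C) gives the 10,11-diol F7, and MnO2 oxidises both allylic alcohols to the 10,11-dialdehyde F8.
  - Weitz–Scheffer epoxidation (H2O2, K2CO3, MeOH, 0 °C) attacks only the C7=C8 enal, from the convex β-face, because C3 of the β-alkoxy enal is a poor acceptor. This gives the 7β,8β-epoxy dialdehyde F9.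
  - NaBH4 (MeOH, 0 °C) reduces both formyl groups to give 19.

Further compounds
F1 | step 10 | methyl 1β-(4-methoxybenzyloxy)-4-oxo-cis-hexahydrocyclopenta[c]pyran-7-carboxylate (C7=C8) | COc1ccc(CO[C@@H]2OCC(=O)[C@H]3CC=C(C(=O)OC)[C@@H]23)cc1
F2 | step 10 | C3=C4 enol triflate of F1 | COc1ccc(CO[C@@H]2OC=C(OS(=O)(=O)C(F)(F)F)[C@H]3CC=C(C(=O)OC)[C@@H]23)cc1
F3 | step 6 | 2-(tert-butyldimethylsilyloxy)buta-1,3-diene | C=CC(=C)O[Si](C)(C)C(C)(C)C
F4 | step 6 | 6-unsubstituted Diels–Alder adduct (C4 ketone, C7=C10 TBS enol ether) | COc1ccc(CO[C@@H]2OCC(=O)[C@H]3CC=C(O[Si](C)(C)C(C)(C)C)C[C@@H]23)cc1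
F5 | step 6 | C3=C4 enol triflate of F4 | COc1ccc(CO[C@@H]2OC=C(OS(=O)(=O)C(F)(F)F)[C@H]3CC=C(O[Si](C)(C)C(C)(C)C)C[C@@H]23)cc1
F6 | step 6 | C11 methyl ester from F5 | COc1ccc(CO[C@@H]2OC=C(C(=O)OC)[C@H]3CC=C(O[Si](C)(C)C(C)(C)C)C[C@@H]23)cc1
F7 | step 12 | 1-O-PMB irida-3,7-diene-10,11-diol | COc1ccc(CO[C@@H]2OC=C(CO)[C@H]3CC=C(CO)[C@@H]23)cc1
F8 | step 12 | 1-O-PMB irida-3,7-diene-10,11-dial | COc1ccc(CO[C@@H]2OC=C(C=O)[C@H]3CC=C(C=O)[C@@H]23)cc1
F9 | step 12 | 7β,8β-epoxy 10,11-dialdehyde | COc1ccc(CO[C@@H]2OC=C(C=O)[C@H]3C[C@@H]4O[C@]4(C=O)[C@@H]23)cc1
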